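**Plan**
Retrosynthesis: the three benzyl ethers are put back and C4 is taken through a carbinol/ketone redox detour to reach a racemic 3-arylchroman-4-one carrying a removable ester at C3. C4–C4a and C3–C4 are then cut together, C4 leaving as CO, and O1–C2 is cut last.
Enabling feature: the C4 carbonyl lies between aromatic C4a of ring A and sp3 C3 of ring C, and C3 is already tied to ring A through O1–C2. CO can therefore be inserted between a C4a–I bond and a C3 ester enolate.
Forward: a ring A iodophenol (from 1) and a ring B 2-arylacrylate (from 8) are joined at O1–C2, ring C is closed by carbonylative C-acylation, and the C3 ester is removed.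
Stereochemistry: C3 is set by Ru–TsDPEN transfer hydrogenation of the racemic ketone with dynamic kinetic resolution, giving the cis-(3R,4R) carbinol. C4 is then re-oxidised and the benzyl ethers are removed without base.

Key step: step 12

Remark: RuCl[(R,R)-TsDPEN](p-cymene) is assumed to deliver hydride in the sense known for simple aryl ketones ((R)-carbinol), which in the cis-isoflavanol corresponds to (3R,4R) and hence to the (3R) ketone.

**Route**

Step 1
Reactants: 1 methyl 3,5-dihydroxy-4-methoxybenzoate
Product: 2 methyl 3,5-bis(benzyloxy)-4-methoxybenzoate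
Conditions: BnBr, K2CO3, DMF, 60 °C
Reagents that add atoms: benzyl bromide, BrCc1ccccc1
Why: Williamson ether synthesis on the two equivalent phenols installs benzyl ethers that tolerate all later steps and leave together by neutral hydrogenolysis at the end.

Step 2
Reactants: 2 methyl 3,5-bis(benzyloxy)-4-methoxybenzoate
Product: 3 [3,5-bis(benzyloxy)-4-methoxyphenyl]methanol
Conditions: LiAlH4, THF, 0 °C to rt
Reagents that add atoms: none
Why: LiAlH4 reduction of a benzoate ester to the benzyl alcohol, with aryl ethers inert to hydride.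

Step 3
Reactants: 3 [3,5-bis(benzyloxy)-4-methoxyphenyl]methanol
Product: 4 3,5-bis(benzyloxy)-4-methoxybenzaldehyde
Conditions: MnO2, CH2Cl2, rt
Reagents that add atoms: none
Why: MnO2 oxidation of a benzylic alcohol should stop cleanly at the aldehyde.

Step 4
Reactants: 4 3,5-bis(benzyloxy)-4-methoxybenzaldehyde
Product: 6 3,5-bis(benzyloxy)-4-methoxyphenol, via aryl formate 5 (not isolated)
Conditions: mCPBA, CH2Cl2, rt; then K2CO3 (cat.), MeOH, rt
Reagents that add atoms: 3-chloroperoxybenzoic acid (mCPBA), OOC(=O)c1cccc(Cl)c1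
Why: Baeyer–Villiger (Dakin-type) oxidation of an electron-rich benzaldehyde proceeds by aryl migration to the formate, and methanolysis frees the phenol only after the peracid is consumed.

Step 5
Reactants: 6 3,5-bis(benzyloxy)-4-methoxyphenol
Product: 7 3,5-bis(benzyloxy)-2-iodo-4-methoxyphenol
Conditions: NIS (1.0 equiv), MeCN, −20 to 0 °C
Reagents that add atoms: N-iodosuccinimide, O=C1CCC(=O)N1I
Why: electrophilic aromatic iodination ortho to the free hydroxyl; the para position is blocked and the two ortho positions are equivalent, so one equivalent of NIS at low temperature should give the mono-iodide at the future C4a.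

Step 6
Reactants: 8 3-hydroxy-4,5-dimethoxybenzaldehyde
Product: 9 3-(benzyloxy)-4,5-dimethoxybenzaldehyde
Conditions: BnBr, K2CO3, DMF, 60 °C
Reagents that add atoms: benzyl bromide, BrCc1ccccc1
Why: Williamson ether synthesis masks the ring B phenol as the same hydrogenolysable ether used on ring A.

Step 7
Reactants: 9 3-(benzyloxy)-4,5-dimethoxybenzaldehyde
Product: 10 2-[3-(benzyloxy)-4,5-dimethoxyphenyl]acetonitrile
Conditions: TosMIC, t-BuOK, DME, −50 °C; then MeOH, reflux
Reagents that add atoms: p-toluenesulfonylmethyl isocyanide (TosMIC), Cc1ccc(cc1)S(=O)(=O)C[N+]#[C-]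
Why: van Leusen reductive cyanation homologates the aromatic aldehyde by one carbon, the aldehyde carbon becoming the benzylic CH2 and the TosMIC methylene carbon the nitrile carbon.

Step 8
Reactants: 10 2-[3-(benzyloxy)-4,5-dimethoxyphenyl]acetonitrile
Product: 11 2-[3-(benzyloxy)-4,5-dimethoxyphenyl]acetic acid
Conditions: KOH, EtOH/H2O, reflux; then aq. HCl
Reagents that add atoms: water, O
Why: alkaline nitrile hydrolysis to the arylacetic acid, which the benzyl and methyl aryl ethers tolerate.

Step 9
Reactants: 11 2-[3-(benzyloxy)-4,5-dimethoxyphenyl]acetic acid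
Product: 12 tert-butyl 2-[3-(benzyloxy)-4,5-dimethoxyphenyl]acetate
Conditions: tert-butyl 2,2,2-trichloroacetimidate, CH2Cl2/cyclohexane, rt
Reagents that add atoms: tert-butyl 2,2,2-trichloroacetimidate, CC(C)(C)OC(=N)C(Cl)(Cl)Cl
Why: imidate esterification transfers the tert-butyl group to the acid under near-neutral conditions, giving an ester that is bulky, non-electrophilic and removable by acid after ring closure.

Step 10
Reactants: 12 tert-butyl 2-[3-(benzyloxy)-4,5-dimethoxyphenyl]acetate
Product: 14 tert-butyl 2-[3-(benzyloxy)-4,5-dimethoxyphenyl]prop-2-enoate, via hydroxymethyl ester 13 (not isolated)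
Conditions: (CH2O)n, K2CO3, Bu4NI (cat.), toluene, 80 °C
Reagents that add atoms: formaldehyde (as paraformaldehyde), C=O
Why: aldol addition of the arylacetate enolate to formaldehyde followed by E1cB dehydration (Knoevenagel-type methylenation) gives the 2-arylacrylate, which is used without storage.

Step 11
Reactants: 7 3,5-bis(benzyloxy)-2-iodo-4-methoxyphenol, 14 tert-butyl 2-[3-(benzyloxy)-4,5-dimethoxyphenyl]prop-2-enoate
Product: 15 tert-butyl 3-[3,5-bis(benzyloxy)-2-iodo-4-methoxyphenoxy]-2-[3-(benzyloxy)-4,5-dimethoxyphenyl]propanoate (racemic)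
Conditions: Cs2CO3 (0.2 equiv), 14 (1.5 equiv), MeCN (concentrated), 40 °C
Reagents that add atoms: none
Why: base-catalysed oxa-Michael addition of the phenoxide to the acrylate forms O1–C2; catalytic base, excess acceptor and moderate temperature hold the reversible addition on the adduct side.

Step 12
Reactants: 15 tert-butyl 3-[3,5-bis(benzyloxy)-2-iodo-4-methoxyphenoxy]-2-[3-(benzyloxy)-4,5-dimethoxyphenyl]propanoate (racemic), 16 carbon monoxide
Product: 17 tert-butyl 5,7-bis(benzyloxy)-3-[3-(benzyloxy)-4,5-dimethoxyphenyl]-6-methoxy-4-oxochromane-3-carboxylate (racemic)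
Conditions: PdCl2(PPh3)2 (5 mol%), Et3N (3 equiv), CO (40 bar), MeCN/toluene, 100 °C
Reagents that add atoms: none
Why: PdCl2(PPh3)2 is reduced in situ to zerovalent palladium, which inserts into the C4a–I bond; CO insertion gives an aroylpalladium iodide (divalent palladium), the C3 ester enolate that Et3N generates reversibly attacks it at carbon, and reductive elimination forms C3–C4 after C4a–C4 and returns zerovalent palladium. The closest known reaction type is the palladium-catalysed carbonylative cyclisation of aryl iodides in which an internal ester or malonate enolate traps the acylpalladium (intramolecular carbonylative alpha-arylation). Ring C closes in a 6-exo-trig sense, the enolate carbon C3 attacking the exocyclic acyl carbon C4 through the O1–C2 tether. C3 becomes a quaternary stereocentre without control, which is harmless because step 13 flattens it again. Three selectivities are needed: CO uptake before direct C3–C4a coupling (40 bar CO makes carbonylation of the aryl–Pd bond outrun closure to the five-membered dihydrobenzofuran); C- over O-acylation (O-closure would need an eight-membered ketene acetal); and acylation over beta-elimination of the ring A aryloxide from the enolate (the weak amine keeps the enolate at a trace stationary level, so Pd-free substrate is reprotonated while substrate already carrying the acyl–Pd is captured at once, and the alpha-aryl group makes C3–H acidic enough for this).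

Step 13
Reactants: 17 tert-butyl 5,7-bis(benzyloxy)-3-[3-(benzyloxy)-4,5-dimethoxyphenyl]-6-methoxy-4-oxochromane-3-carboxylate (racemic)
Product: 19 racemic 5,7-bis(benzyloxy)-3-[3-(benzyloxy)-4,5-dimethoxyphenyl]-6-methoxychroman-4-one, via keto acid 18 (not isolated)
Conditions: TFA/CH2Cl2 (1:4), 0 °C to rt; then toluene, 60 °C
Reagents that add atoms: none
Why: acidolysis of the tert-butyl ester (E1 loss of isobutene) gives a beta-keto acid that decarboxylates through the cyclic six-membered transition state, while aryl benzyl ethers should tolerate brief cold TFA.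

Step 14
Reactants: 19 racemic 5,7-bis(benzyloxy)-3-[3-(benzyloxy)-4,5-dimethoxyphenyl]-6-methoxychroman-4-one
Product: 20 (3R,4R)-5,7-bis(benzyloxy)-3-[3-(benzyloxy)-4,5-dimethoxyphenyl]-6-methoxychroman-4-ol (cis)
Conditions: RuCl[(R,R)-TsDPEN](p-cymene) (3 mol%), HCO2H/Et3N (1:3), EtOAc, 40 °C
Reagents that add atoms: none
Why: Noyori–Ikariya asymmetric transfer hydrogenation with dynamic kinetic resolution: Et3N epimerises C3 through the enol, and the (R,R) catalyst reduces only the (3R) ketone quickly, from the face that gives the (4R) carbinol cis to the C3 aryl group, so C3 and C4 are set together.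

Step 15
Reactants: 20 (3R,4R)-5,7-bis(benzyloxy)-3-[3-(benzyloxy)-4,5-dimethoxyphenyl]-6-methoxychroman-4-ol
Product: 21 (3R)-5,7-bis(benzyloxy)-3-[3-(benzyloxy)-4,5-dimethoxyphenyl]-6-methoxychroman-4-one
Conditions: Dess–Martin periodinane, CH2Cl2, 0 °C to rt, no base; rapid neutral work-up
Reagents that add atoms: none
Why: Dess–Martin oxidation returns the C4 ketone under non-basic conditions, so the C3 configuration set in step 14 is carried over.

Step 16
Reactants: 21 (3R)-5,7-bis(benzyloxy)-3-[3-(benzyloxy)-4,5-dimethoxyphenyl]-6-methoxychroman-4-one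
Product: 22 (3R)-5,7-dihydroxy-3-(3-hydroxy-4,5-dimethoxyphenyl)-6-methoxychroman-4-one (target)
Conditions: H2 (1 atm), Pd/C, EtOAc, rt
Reagents that add atoms: none
Why: catalytic hydrogenolysis cleaves the three benzyl ethers under neutral conditions that should neither enolise C3 nor reduce the ketone, which becomes hydrogen-bonded to the freed C5 hydroxyl.

**Compound list**
1 | methyl 3,5-dihydroxy-4-methoxybenzoate | COC(=O)c1cc(O)c(OC)c(O)c1 | starting material
2 | methyl 3,5-bis(benzyloxy)-4-methoxybenzoate | COC(=O)c1cc(OCc2ccccc2)c(OC)c(OCc2ccccc2)c1 | intermediate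
3 | [3,5-bis(benzyloxy)-4-methoxyphenyl]methanol | OCc1cc(OCc2ccccc2)c(OC)c(OCc2ccccc2)c1 | intermediate
4 | 3,5-bis(benzyloxy)-4-methoxybenzaldehyde | O=Cc1cc(OCc2ccccc2)c(OC)c(OCc2ccccc2)c1 | intermediate
5 | 3,5-bis(benzyloxy)-4-methoxyphenyl formate | O=COc1cc(OCc2ccccc2)c(OC)c(OCc2ccccc2)c1 | intermediate
6 | 3,5-bis(benzyloxy)-4-methoxyphenol | Oc1cc(OCc2ccccc2)c(OC)c(OCc2ccccc2)c1 | intermediate
7 | 3,5-bis(benzyloxy)-2-iodo-4-methoxyphenol | Oc1cc(OCc2ccccc2)c(OC)c(OCc2ccccc2)c1I | intermediate
8 | 3-hydroxy-4,5-dimethoxybenzaldehyde | COc1cc(C=O)cc(O)c1OC | starting material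
9 | 3-(benzyloxy)-4,5-dimethoxybenzaldehyde | COc1cc(C=O)cc(OCc2ccccc2)c1OC | intermediate
10 | 2-[3-(benzyloxy)-4,5-dimethoxyphenyl]acetonitrile | COc1cc(CC#N)cc(OCc2ccccc2)c1OC | intermediate
11 | 2-[3-(benzyloxy)-4,5-dimethoxyphenyl]acetic acid | COc1cc(CC(=O)O)cc(OCc2ccccc2)c1OC | intermediate
12 | tert-butyl 2-[3-(benzyloxy)-4,5-dimethoxyphenyl]acetate | COc1cc(CC(=O)OC(C)(C)C)cc(OCc2ccccc2)c1OC | intermediate
13 | tert-butyl 2-[3-(benzyloxy)-4,5-dimethoxyphenyl]-3-hydroxypropanoate (racemic) | COc1cc(C(CO)C(=O)OC(C)(C)C)cc(OCc2ccccc2)c1OC | intermediate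
14 | tert-butyl 2-[3-(benzyloxy)-4,5-dimethoxyphenyl]prop-2-enoate | COc1cc(C(=C)C(=O)OC(C)(C)C)cc(OCc2ccccc2)c1OC | intermediate
15 | tert-butyl 3-[3,5-bis(benzyloxy)-2-iodo-4-methoxyphenoxy]-2-[3-(benzyloxy)-4,5-dimethoxyphenyl]propanoate (racemic) | CC(C)(C)OC(=O)C(COc1cc(OCc2ccccc2)c(OC)c(OCc2ccccc2)c1I)c1cc(OCc2ccccc2)c(OC)c(OC)c1 | intermediate
16 | carbon monoxide | [C-]#[O+] | starting material
17 | tert-butyl 5,7-bis(benzyloxy)-3-[3-(benzyloxy)-4,5-dimethoxyphenyl]-6-methoxy-4-oxochromane-3-carboxylate (racemic) | CC(C)(C)OC(=O)C1(c2cc(OCc3ccccc3)c(OC)c(OC)c2)COc2cc(OCc3ccccc3)c(OC)c(OCc3ccccc3)c2C1=O | intermediate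
18 | 5,7-bis(benzyloxy)-3-[3-(benzyloxy)-4,5-dimethoxyphenyl]-6-methoxy-4-oxochromane-3-carboxylic acid (racemic) | OC(=O)C1(c2cc(OCc3ccccc3)c(OC)c(OC)c2)COc2cc(OCc3ccccc3)c(OC)c(OCc3ccccc3)c2C1=O | intermediate
19 | racemic 5,7-bis(benzyloxy)-3-[3-(benzyloxy)-4,5-dimethoxyphenyl]-6-methoxychroman-4-one | COc1cc(C2COc3cc(OCc4ccccc4)c(OC)c(OCc4ccccc4)c3C2=O)cc(OCc2ccccc2)c1OC | intermediate
20 | (3R,4R)-5,7-bis(benzyloxy)-3-[3-(benzyloxy)-4,5-dimethoxyphenyl]-6-methoxychroman-4-ol | COc1cc([C@@H]2COc3cc(OCc4ccccc4)c(OC)c(OCc4ccccc4)c3[C@@H]2O)cc(OCc2ccccc2)c1OC | intermediate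
21 | (3R)-5,7-bis(benzyloxy)-3-[3-(benzyloxy)-4,5-dimethoxyphenyl]-6-methoxychroman-4-one | COc1cc([C@@H]2COc3cc(OCc4ccccc4)c(OC)c(OCc4ccccc4)c3C2=O)cc(OCc2ccccc2)c1OC | intermediate
22 | (3R)-5,7-dihydroxy-3-(3-hydroxy-4,5-dimethoxyphenyl)-6-methoxychroman-4-one | COc1cc([C@@H]2COc3cc(O)c(OC)c(O)c3C2=O)cc(O)c1OC | target

**Step count**
Total: 16 steps. Longest linear sequence: 11 steps (steps 1–5 then 11–16 from 1; the branch from 8 through steps 6–10 is equally long).

**Steps most likely to fail**

1. Step 12. Enolisation of C3 by the amine may be too slow for ring closure, so that the aroylpalladium intermediate is diverted by hydrolysis or reduction. If a stronger base is used to compensate, beta-elimination of the ring A aryloxide from the C3 enolate may outrun acylation. Direct C3–C4a coupling without CO uptake is a lesser risk. The fallback sets out from 15 and returns at 17; it separates the two bond formations while still bringing in C4 as CO. Carbonylation of 15 in the presence of pentafluorophenol (Pd(OAc)2, Xantphos, CO 1 bar, Et3N, toluene, 80 °C) is an aryloxycarbonylation that needs no enolate and should give the pentafluorophenyl ester F1. Treatment of that ester with LiN(SiMe3)2 in THF at −78 °C then closes ring C by Dieckmann-type C-acylation. At this temperature the lithium enolate should not eliminate, and the non-nucleophilic pentafluorophenoxide cannot reopen the quaternary beta-keto ester 17.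

2. Step 11. The oxa-Michael addition is an equilibrium that the acidic, ortho-iodinated phenol may leave on the side of the components, and the 2-arylacrylate may dimerise or polymerise meanwhile. The fallback sets out from 12 and 7 and returns at 15. The formaldehyde aldol is stopped at the hydroxymethyl stage ((CH2O)n, NaHCO3 cat., DMSO, rt) and the hydroxy ester 13 is isolated. It is then coupled with 7 under Mitsunobu conditions (PPh3, DIAD, toluene, 0 °C), an irreversible SN2 etherification at the primary carbinol. No new compound arises (F0).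

3. Step 14. Hydride transfer to a carbonyl flanked by the C5 benzyloxy group may be slow, or C3 epimerisation may lag behind reduction; either would erode conversion, the cis preference and enantiomeric purity. The fallback sets out from 19 and returns at 21, skipping steps 14 and 15. Racemic 19 is resolved by preparative chromatography on a chiral stationary phase (cellulose tris(3,5-dimethylphenylcarbamate)). The (3R) enantiomer is 21; the (3S)-5,7-bis(benzyloxy)-3-[3-(benzyloxy)-4,5-dimethoxyphenyl]-6-methoxychroman-4-one F2 is racemised back to 19 with Et3N in toluene and recycled.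

**Further compounds**
F1 | step 12 | tert-butyl 3-{3,5-bis(benzyloxy)-4-methoxy-2-[(pentafluorophenoxy)carbonyl]phenoxy}-2-[3-(benzyloxy)-4,5-dimethoxyphenyl]propanoate (racemic) | CC(C)(C)OC(=O)C(COc1cc(OCc2ccccc2)c(OC)c(OCc2ccccc2)c1C(=O)Oc1c(F)c(F)c(F)c(F)c1F)c1cc(OCc2ccccc2)c(OC)c(OC)c1
F0 | step 11 | none | none
F2 | step 14 | (3S)-5,7-bis(benzyloxy)-3-[3-(benzyloxy)-4,5-dimethoxyphenyl]-6-methoxychroman-4-one | COc1cc([C@H]2COc3cc(OCc4ccccc4)c(OC)c(OCc4ccccc4)c3C2=O)cc(OCc2ccccc2)c1OC
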